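**Overview**

Retrosynthesis: the isopropyl ether, the chelated 5‑O‑methyl group and the C3 hydroxyl are stripped back to a 5,7,4'‑trimethoxyflavone. Ring C is then cut at O1–C2 and at C4–C4a, giving a ring A aryllithium and the cinnamoyl Weinreb amide of ring B. Last, the C8–C(benzylic) bond is cut, giving a ring A boronic ester and a 1‑(4‑alkoxyphenyl)ethyl carbamate.
Forward: ring A, ring B and the phenol ring are bought arenes. The phenol ring and ring A are joined at the stereocentre (step 5), the anisyl C3 unit is acylated onto ring A (step 8), ring C is closed last (step 10), then C3 is hydroxylated and two ethers are cleaved.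
Enabling feature: the only stereocentre is the CH(CH3) carbon bonded to C8 of ring A (between C7–OMe and C8a–O1) and to the 4‑hydroxyphenyl ring. That methine carbon is the carbinol carbon of a 1‑arylethanol in disguise, and C8 can carry boron, so the crowded aryl–C bond can be made by an aryl shift from boron to carbon.
Stereochemistry: set once, by transfer hydrogenation of ketone 1 with RuCl[(S,S)-TsDPEN](p-cymene) to the (S)‑alcohol. It is carried over stereospecifically (retention in lithiation and borylation, inversion in the aryl shift, retention in protodeboronation) to the (R)‑diarylethane, and no later step touches it.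

Key step: step 5

Assumptions: ketone 1 is bought as such. Species 16 and 19 carry one extra, uncontrolled stereocentre that is destroyed within the same step, so they are written without a descriptor at that atom.

**Route**

Step 1
Reactants: 1 1-(4-isopropoxyphenyl)ethanone
Product: 2 (S)-1-(4-isopropoxyphenyl)ethanol
Conditions: RuCl[(S,S)-TsDPEN](p-cymene) (1 mol%), HCO2H/Et3N (5:2), 30 °C
Reagents that add atoms: none
Why: Asymmetric transfer hydrogenation of an aryl methyl ketone, in which the (S,S)-TsDPEN ligand on ruthenium fixes the face that receives hydride and proton through the six-membered NH/RuH transition state, which for acetophenones should give the (S)-carbinol, while formic acid as hydrogen source makes the reduction of this electron-rich ketone irreversible.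

Step 2
Reactants: 2 (S)-1-(4-isopropoxyphenyl)ethanol
Product: 3 (S)-1-(4-isopropoxyphenyl)ethyl N,N-diisopropylcarbamate
Conditions: iPr2NCOCl, Et3N, CH2Cl2, reflux
Reagents that add atoms: N,N-diisopropylcarbamoyl chloride, CC(C)N(C(C)C)C(Cl)=O
Why: O-Carbamoylation of a secondary alcohol with a carbamoyl chloride takes place at oxygen only, so the carbinol configuration is untouched and the hindered carbamate needed to direct and stabilise the benzylic lithiation is in place.

Step 3
Reactants: 4 3,5-dimethoxyphenol
Product: 5 1,3-dimethoxy-5-(methoxymethoxy)benzene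
Conditions: MOMCl, iPr2NEt, CH2Cl2, 0 °C → rt
Reagents that add atoms: chloromethyl methyl ether, COCCl
Why: O-Alkylation of the phenol with MOMCl (acetal ether formation) installs the group that serves twice as the director of ortho-metalation and later frees the ring oxygen O1 under mild acid.

Step 4
Reactants: 5 1,3-dimethoxy-5-(methoxymethoxy)benzene
Product: 8 2-[2,4-dimethoxy-6-(methoxymethoxy)phenyl]-5,5-dimethyl-1,3,2-dioxaborinane, via aryllithium 6 (not isolated), via lithium triisopropoxyborate 7 (not isolated)
Conditions: n-BuLi, THF, 0 °C; B(OiPr)3, −78 °C → rt; neopentyl glycol, AcOH, rt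
Reagents that add atoms: triisopropyl borate, CC(C)OB(OC(C)C)OC(C)C; neopentyl glycol (2,2-dimethylpropane-1,3-diol), OCC(C)(C)CO
Why: Directed ortho-metalation, in which the MOM ether and the neighbouring methoxy group co-operate so that n-BuLi removes the proton between them (the two such positions are equivalent by symmetry), followed by borate trapping and in-flask transesterification with the diol, which avoids isolating the protodeboronation-prone free di-ortho-alkoxy boronic acid.

Step 5
Reactants: 3 (S)-1-(4-isopropoxyphenyl)ethyl N,N-diisopropylcarbamate and 8 2-[2,4-dimethoxy-6-(methoxymethoxy)phenyl]-5,5-dimethyl-1,3,2-dioxaborinane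
Product: 11 (R)-2-{1-[2,4-dimethoxy-6-(methoxymethoxy)phenyl]-1-(4-isopropoxyphenyl)ethyl}-5,5-dimethyl-1,3,2-dioxaborinane, via lithiated carbamate 9 (not isolated), via boronate complex 10 (not isolated)
Conditions: s-BuLi, Et2O, −78 °C; 8 in Et2O, −78 °C; MgBr2 (1 M in MeOH), −78 °C → rt
Reagents that add atoms: none
Why: s-BuLi removes the benzylic proton of 3 under direction of the carbamate carbonyl to give the configurationally stable organolithium 9 with retention, and 9 bonds to the boron of 8 on its lithium-bearing face (retention) to give boronate 10. On warming with MgBr2/MeOH the electron-rich ring A aryl group shifts from boron to carbon anti-periplanar to the departing carbamate (inversion at carbon), which forms the C8–C(benzylic) bond and the fully substituted centre of 11. The closest known reaction type is the lithiation–borylation (1,2-metallate rearrangement) of enantioenriched secondary benzylic carbamates with aryl boronic esters; no ring is closed. The new stereocentre is controlled by the (S)-carbinol centre of 3 alone, since retention in lithiation and borylation followed by invertive migration maps (S)-3 onto (R)-11. The step needs complete enantiospecificity, meaning boronate formation that does not revert and migration that outruns racemisation of 9; the small neopentyl glycol ester on a boron flanked by OMOM and OMe, the low temperature and the MgBr2/MeOH promoter, which speeds migration and protonates any released 9, are there to secure it. The di-ortho-oxygenated ring carbon is never attacked from outside, because the hindered bond is made by intramolecular migration of a good migrating group.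

Step 6
Reactants: 11 (R)-2-{1-[2,4-dimethoxy-6-(methoxymethoxy)phenyl]-1-(4-isopropoxyphenyl)ethyl}-5,5-dimethyl-1,3,2-dioxaborinane
Product: 12 (R)-1,5-dimethoxy-2-[1-(4-isopropoxyphenyl)ethyl]-3-(methoxymethoxy)benzene
Conditions: CsF, H2O (1.1 equiv), 1,4-dioxane, 45 °C
Reagents that add atoms: none
Why: Fluoride-promoted protodeboronation of a tertiary diarylalkyl boronic ester, in which the fluoroboronate formed with CsF is protonated by water at carbon on the face of the departing boron, so that C–B is replaced by C–H with retention and (R)-11 should give (R)-12 without any acid touching the electron-rich diarylethane.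

Step 7
Reactants: 13 (E)-4-methoxycinnamic acid
Product: 14 (E)-N-methoxy-N-methyl-3-(4-methoxyphenyl)acrylamide
Conditions: MeNHOMe·HCl, EDC·HCl, 4-(dimethylamino)pyridine (cat.), iPr2NEt, CH2Cl2, rt
Reagents that add atoms: N,O-dimethylhydroxylamine hydrochloride, CNOC.Cl
Why: Carbodiimide-mediated amide coupling of the acid with N,O-dimethylhydroxylamine gives the Weinreb amide and leaves the (E)-alkene unchanged.

Step 8
Reactants: 12 (R)-1,5-dimethoxy-2-[1-(4-isopropoxyphenyl)ethyl]-3-(methoxymethoxy)benzene and 14 (E)-N-methoxy-N-methyl-3-(4-methoxyphenyl)acrylamide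
Product: 17 (R,E)-1-{3-[1-(4-isopropoxyphenyl)ethyl]-4,6-dimethoxy-2-(methoxymethoxy)phenyl}-3-(4-methoxyphenyl)prop-2-en-1-one, via aryllithium 15 (not isolated), via lithium hemiaminal adduct 16 (not isolated)
Conditions: n-BuLi, TMEDA, THF, 0 °C; 14, −78 → −20 °C; AcOH, −78 °C
Reagents that add atoms: none
Why: Directed ortho-metalation followed by Weinreb ketone synthesis, in which the MOM chain, turned toward the free ring C–H by its bulky neighbour, directs n-BuLi to the carbon between OMOM and OMe rather than to the one between the two methoxy groups, the aryllithium adds once to the amide carbonyl because the chelated adduct 16 persists until the quench, and the methine C–H, held near the plane of ring A and poorly aligned with its pi system, should stay in place.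

Step 9
Reactants: 17 (R,E)-1-{3-[1-(4-isopropoxyphenyl)ethyl]-4,6-dimethoxy-2-(methoxymethoxy)phenyl}-3-(4-methoxyphenyl)prop-2-en-1-one
Product: 18 (R,E)-1-{2-hydroxy-3-[1-(4-isopropoxyphenyl)ethyl]-4,6-dimethoxyphenyl}-3-(4-methoxyphenyl)prop-2-en-1-one
Conditions: HCl (1.25 M in MeOH), THF, 40 °C
Reagents that add atoms: none
Why: Acid-catalysed acetal methanolysis of the MOM ether, which is fast for an ether ortho to a carbonyl group and is run only after the acyl group has lowered the tendency of ring A to ipso-protonation, so the benzylic C–C bond and its stereocentre should be safe, and any flavanone 19 formed at this stage converges in step 10.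

Step 10
Reactants: 18 (R,E)-1-{2-hydroxy-3-[1-(4-isopropoxyphenyl)ethyl]-4,6-dimethoxyphenyl}-3-(4-methoxyphenyl)prop-2-en-1-one
Product: 20 8-[(R)-1-(4-isopropoxyphenyl)ethyl]-5,7-dimethoxy-2-(4-methoxyphenyl)-4H-chromen-4-one, via flavanone 19 (not isolated)
Conditions: I2 (10 mol%), DMSO, 120 °C
Reagents that add atoms: none
Why: Iodine-catalysed oxidative cyclisation of a 2'-hydroxychalcone in DMSO, in which 6-endo-trig oxa-Michael closure of the phenol onto the enone forms the O1–C2 bond (flavanone 19), iodination at C3 and loss of HI give the flavone and DMSO reoxidises HI; this is preferred to alkaline peroxide cyclisation, which with a 6'-methoxy chalcone tends toward aurones.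

Step 11
Reactants: 20 8-[(R)-1-(4-isopropoxyphenyl)ethyl]-5,7-dimethoxy-2-(4-methoxyphenyl)-4H-chromen-4-one
Product: 23 3-hydroxy-8-[(R)-1-(4-isopropoxyphenyl)ethyl]-5,7-dimethoxy-2-(4-methoxyphenyl)-4H-chromen-4-one, via 3-lithioflavone 21 (not isolated), via lithium trimethoxyborate 22 (not isolated)
Conditions: LDA, THF, −78 °C; B(OMe)3, −78 → 0 °C; AcOH, 30% aq H2O2, 0 °C → rt
Reagents that add atoms: hydrogen peroxide, OO
Why: C3 lithiation, borate trapping and peroxide oxidation of a flavone, in which LDA removes the vinylic C3 proton next to the carbonyl oxygen that holds the lithium, the vinyllithium is trapped at boron and the C–B bond is oxidised to C–OH, while the diarylmethine proton is kinetically far slower to leave at −78 °C.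

Step 12
Reactants: 23 3-hydroxy-8-[(R)-1-(4-isopropoxyphenyl)ethyl]-5,7-dimethoxy-2-(4-methoxyphenyl)-4H-chromen-4-one
Product: 24 3,5-dihydroxy-8-[(R)-1-(4-hydroxyphenyl)ethyl]-7-methoxy-2-(4-methoxyphenyl)-4H-chromen-4-one (CNP0223021.1)
Conditions: BCl3 (1 M in CH2Cl2, 6 equiv), CH2Cl2, −78 → 0 °C; then H2O
Reagents that add atoms: none
Why: Lewis-acid ether cleavage with BCl3 is selective for the secondary isopropyl aryl ether and for the 5-methoxy group, which is activated by chelation of boron between C4=O and O5, while the unchelated 7- and 4'-methoxy groups should survive at or below 0 °C and the stereocentre is not involved.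

**Compound list**

1 | 1-(4-isopropoxyphenyl)ethanone | CC(=O)c1ccc(OC(C)C)cc1 | starting material
2 | (S)-1-(4-isopropoxyphenyl)ethanol | C[C@H](O)c1ccc(OC(C)C)cc1 | intermediate
3 | (S)-1-(4-isopropoxyphenyl)ethyl N,N-diisopropylcarbamate | C[C@H](OC(=O)N(C(C)C)C(C)C)c1ccc(OC(C)C)cc1 | intermediate
4 | 3,5-dimethoxyphenol | COc1cc(O)cc(OC)c1 | starting material
5 | 1,3-dimethoxy-5-(methoxymethoxy)benzene | COCOc1cc(OC)cc(OC)c1 | intermediate
6 | [2,4-dimethoxy-6-(methoxymethoxy)phenyl]lithium | COCOc1cc(OC)cc(OC)c1[Li] | intermediate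
7 | lithium [2,4-dimethoxy-6-(methoxymethoxy)phenyl]triisopropoxyborate | COCOc1cc(OC)cc(OC)c1[B-](OC(C)C)(OC(C)C)OC(C)C.[Li+] | intermediate
8 | 2-[2,4-dimethoxy-6-(methoxymethoxy)phenyl]-5,5-dimethyl-1,3,2-dioxaborinane | COCOc1cc(OC)cc(OC)c1B1OCC(C)(C)CO1 | intermediate
9 | (S)-1-lithio-1-(4-isopropoxyphenyl)ethyl N,N-diisopropylcarbamate | C[C@]([Li])(OC(=O)N(C(C)C)C(C)C)c1ccc(OC(C)C)cc1 | intermediate
10 | lithium boronate from 9 and 8 (B bonded to the carbamate carbon, (S) at carbon) | C[C@]([B-]1(c2c(OC)cc(OC)cc2OCOC)OCC(C)(C)CO1)(OC(=O)N(C(C)C)C(C)C)c1ccc(OC(C)C)cc1.[Li+] | intermediate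
11 | (R)-2-{1-[2,4-dimethoxy-6-(methoxymethoxy)phenyl]-1-(4-isopropoxyphenyl)ethyl}-5,5-dimethyl-1,3,2-dioxaborinane | COCOc1cc(OC)cc(OC)c1[C@](B1OCC(C)(C)CO1)(C)c1ccc(OC(C)C)cc1 | intermediate
12 | (R)-1,5-dimethoxy-2-[1-(4-isopropoxyphenyl)ethyl]-3-(methoxymethoxy)benzene | COCOc1cc(OC)cc(OC)c1[C@H](C)c1ccc(OC(C)C)cc1 | intermediate
13 | (E)-4-methoxycinnamic acid | COc1ccc(/C=C/C(=O)O)cc1 | starting material
14 | (E)-N-methoxy-N-methyl-3-(4-methoxyphenyl)acrylamide | CON(C)C(=O)/C=C/c1ccc(OC)cc1 | intermediate
15 | {3-[(R)-1-(4-isopropoxyphenyl)ethyl]-4,6-dimethoxy-2-(methoxymethoxy)phenyl}lithium | COCOc1c([C@H](C)c2ccc(OC(C)C)cc2)c(OC)cc(OC)c1[Li] | intermediate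
16 | lithium alkoxide of the N-methoxy-N-methyl hemiaminal from 15 and 14 | COCOc1c([C@H](C)c2ccc(OC(C)C)cc2)c(OC)cc(OC)c1C(O[Li])(N(C)OC)/C=C/c1ccc(OC)cc1 | intermediate
17 | (R,E)-1-{3-[1-(4-isopropoxyphenyl)ethyl]-4,6-dimethoxy-2-(methoxymethoxy)phenyl}-3-(4-methoxyphenyl)prop-2-en-1-one | COCOc1c([C@H](C)c2ccc(OC(C)C)cc2)c(OC)cc(OC)c1C(=O)/C=C/c1ccc(OC)cc1 | intermediate
18 | (R,E)-1-{2-hydroxy-3-[1-(4-isopropoxyphenyl)ethyl]-4,6-dimethoxyphenyl}-3-(4-methoxyphenyl)prop-2-en-1-one | Oc1c([C@H](C)c2ccc(OC(C)C)cc2)c(OC)cc(OC)c1C(=O)/C=C/c1ccc(OC)cc1 | intermediate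
19 | 8-[(R)-1-(4-isopropoxyphenyl)ethyl]-5,7-dimethoxy-2-(4-methoxyphenyl)chroman-4-one (C2 epimers) | COc1ccc(C2CC(=O)c3c(OC)cc(OC)c([C@H](C)c4ccc(OC(C)C)cc4)c3O2)cc1 | intermediate
20 | 8-[(R)-1-(4-isopropoxyphenyl)ethyl]-5,7-dimethoxy-2-(4-methoxyphenyl)-4H-chromen-4-one | COc1ccc(-c2cc(=O)c3c(OC)cc(OC)c([C@H](C)c4ccc(OC(C)C)cc4)c3o2)cc1 | intermediate
21 | 3-lithio derivative of flavone 20 | COc1ccc(-c2oc3c([C@H](C)c4ccc(OC(C)C)cc4)c(OC)cc(OC)c3c(=O)c2[Li])cc1 | intermediate
22 | lithium trimethoxy(flavon-3-yl)borate from 21 | COc1ccc(-c2oc3c([C@H](C)c4ccc(OC(C)C)cc4)c(OC)cc(OC)c3c(=O)c2[B-](OC)(OC)OC)cc1.[Li+] | intermediate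
23 | 3-hydroxy-8-[(R)-1-(4-isopropoxyphenyl)ethyl]-5,7-dimethoxy-2-(4-methoxyphenyl)-4H-chromen-4-one | COc1ccc(-c2oc3c([C@H](C)c4ccc(OC(C)C)cc4)c(OC)cc(OC)c3c(=O)c2O)cc1 | intermediate
24 | 3,5-dihydroxy-8-[(R)-1-(4-hydroxyphenyl)ethyl]-7-methoxy-2-(4-methoxyphenyl)-4H-chromen-4-one (CNP0223021.1) | COc1ccc(-c2oc3c([C@H](C)c4ccc(O)cc4)c(OC)cc(O)c3c(=O)c2O)cc1 | target

**Step count and risks**

Total step count: 12. Longest linear sequence: 9 steps (steps 1, 2, 5, 6, 8, 9, 10, 11, 12 from ketone 1; the branch from phenol 4 through steps 3 and 4 is equally long).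

Steps most likely to fail:

Step 5 (key step). Boronate formation at a boron atom flanked by OMOM and OMe may be slow and reversible. Organolithium 9 would then be released and racemise before the aryl group migrates, or be protonated when methanol is added, which would erode enantiopurity or stall conversion. Fallback: the same stereocentre is set by Brønsted-acid-catalysed asymmetric transfer hydrogenation through an ortho-quinone methide, using the oxygen that becomes O1 as the handle. It sets out from 5 and 1. Aryllithium 6, made as in step 4 and transmetalated with CeCl3 to suppress enolisation, adds to ketone 1 to give racemic 1-[2,4-dimethoxy-6-(methoxymethoxy)phenyl]-1-(4-isopropoxyphenyl)ethanol F1. p-Toluenesulfonic acid in methanol, then warm toluene, removes the MOM group and dehydrates the tertiary alcohol to 2-[1-(4-isopropoxyphenyl)vinyl]-3,5-dimethoxyphenol F2. The chiral phosphoric acid 3,3'-bis(2,4,6-triisopropylphenyl)-1,1'-binaphthyl-2,2'-diyl hydrogen phosphate (the antipode that delivers the (R) product) with a Hantzsch ester protonates the alkene to the ortho-quinone methide and transfers hydride to one face. This should give (R)-2-[1-(4-isopropoxyphenyl)ethyl]-3,5-dimethoxyphenol F3. MOMCl/iPr2NEt then gives 12, where the route is rejoined.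

Step 8. The aryllithium 15, shielded on both sides, may attack the enamide sluggishly or in conjugate fashion at the β-carbon, and long exposure to base could begin to remove the methine proton. Fallback: the enone is built by aldol condensation instead of being delivered whole. It sets out from 12. Lithiation as in step 8 and trapping with the small electrophile N-methoxy-N-methylacetamide should give (R)-1-{3-[1-(4-isopropoxyphenyl)ethyl]-4,6-dimethoxy-2-(methoxymethoxy)phenyl}ethanone F4. Claisen–Schmidt condensation with 4-methoxybenzaldehyde (KOH, EtOH, rt) then gives chalcone 17, where the route is rejoined.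

Step 11. LDA may deprotonate C3 incompletely or compete at the diarylmethine (racemisation), and the hindered C3 borate may oxidise poorly. Fallback: the C3 oxygen is introduced before ring closure. It sets out from chalcone 17. Weitz–Scheffer epoxidation (H2O2, NaOH, MeOH/THF, 0 °C) should give {3-[(R)-1-(4-isopropoxyphenyl)ethyl]-4,6-dimethoxy-2-(methoxymethoxy)phenyl}[trans-3-(4-methoxyphenyl)oxiran-2-yl]methanone F5 as two trans diastereomers, one of which is drawn below. Methanolic HCl removes the MOM group, and the freed phenol opens the epoxide at the benzylic carbon (6-endo) to give trans-3-hydroxy-8-[(R)-1-(4-isopropoxyphenyl)ethyl]-5,7-dimethoxy-2-(4-methoxyphenyl)chroman-4-one F6, again one diastereomer drawn. Dehydrogenation with I2/KOAc in AcOH at 100 °C gives flavonol 23, where the route is rejoined; the flavone 20 is bypassed.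

**Further compounds**

F1 | step 5 | 1-[2,4-dimethoxy-6-(methoxymethoxy)phenyl]-1-(4-isopropoxyphenyl)ethanol (racemic) | COCOc1cc(OC)cc(OC)c1C(C)(O)c1ccc(OC(C)C)cc1
F2 | step 5 | 2-[1-(4-isopropoxyphenyl)vinyl]-3,5-dimethoxyphenol | C=C(c1ccc(OC(C)C)cc1)c1c(O)cc(OC)cc1OC
F3 | step 5 | (R)-2-[1-(4-isopropoxyphenyl)ethyl]-3,5-dimethoxyphenol | COc1cc(O)c([C@H](C)c2ccc(OC(C)C)cc2)c(OC)c1
F4 | step 8 | (R)-1-{3-[1-(4-isopropoxyphenyl)ethyl]-4,6-dimethoxy-2-(methoxymethoxy)phenyl}ethanone | COCOc1c([C@H](C)c2ccc(OC(C)C)cc2)c(OC)cc(OC)c1C(C)=O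
F5 | step 11 | {3-[(R)-1-(4-isopropoxyphenyl)ethyl]-4,6-dimethoxy-2-(methoxymethoxy)phenyl}[trans-3-(4-methoxyphenyl)oxiran-2-yl]methanone | COCOc1c([C@H](C)c2ccc(OC(C)C)cc2)c(OC)cc(OC)c1C(=O)[C@H]1O[C@@H]1c1ccc(OC)cc1
F6 | step 11 | trans-3-hydroxy-8-[(R)-1-(4-isopropoxyphenyl)ethyl]-5,7-dimethoxy-2-(4-methoxyphenyl)chroman-4-one | COc1ccc([C@@H]2[C@H](C(=O)c3c(OC)cc(OC)c([C@H](C)c4ccc(OC(C)C)cc4)c3O2)O)cc1
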